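**Strategy.** Numbering follows the isochroman-1-one ring. The lactone ring is opened in thought at C3–C4 and C1–C8a, which reveals its C3–O2–C1(=O) segment as an O-alkyl N,N-diisopropylcarbamate: C3 can be lithiated enantioselectively next to oxygen and C1 is a latent acyl donor. The partner is a benzylic bromide with bromine on C8a, ortho to the C8 oxygen. In one flask the lithiated carbamate is benzylated (C3–C4, C3 set), C8a is lithiated by bromine–lithium exchange, and the aryllithium captures the carbamoyl carbon (C1–C8a). Acid then closes the lactone ring and frees the three hydroxyls. The side-chain carbinol comes from (S)-1,2-epoxybutane.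

Key step: step 7

Remark: (−)-sparteine, (S)-1,2-epoxybutane, 8-bromooctan-1-ol, N,N-diisopropylcarbamoyl chloride and 3,5-dihydroxybenzyl alcohol are taken as purchasable.

**Fragment A (carbamate)**

Step 1
Reactants: 1 8-bromooctan-1-ol; 2 N,N-diisopropylcarbamoyl chloride
Product: 3 8-bromooctyl N,N-diisopropylcarbamate
Conditions: iPr2NEt (1.5 equiv), toluene, 100 °C
Reagents that add atoms: none
Why: Acylation of the primary alcohol by the carbamoyl chloride (carbamate formation) with a hindered amine base that cannot be quaternised by the primary bromide.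

Step 2
Reactants: 3 8-bromooctyl N,N-diisopropylcarbamate; 4 (S)-2-ethyloxirane
Product: 6 (10S)-10-hydroxydodecyl N,N-diisopropylcarbamate, via alkylmagnesium bromide 5 (not isolated)
Conditions: Mg, I2 (cat.), THF, 40 °C; then CuI (10 mol %), 4, −30 → 0 °C; aq. HCl (1 M) work-up
Reagents that add atoms: none
Why: Magnesium insertion into the primary C–Br bond followed by CuI-catalysed SN2 opening of the terminal epoxide at its CH2 carbon (Grignard epoxide opening) leaves the stereocentre of 4 untouched and should deliver the (S)-carbinol, the diisopropylcarbamate being inert to alkylmagnesium halides at these temperatures.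

Step 3
Reactants: 6 (10S)-10-hydroxydodecyl N,N-diisopropylcarbamate
Product: 7 (10S)-10-[(tert-butyldimethylsilyl)oxy]dodecyl N,N-diisopropylcarbamate
Conditions: TBSCl, imidazole, DMF, 23 °C
Reagents that add atoms: tert-butyldimethylsilyl chloride, CC(C)(C)[Si](C)(C)Cl
Why: Imidazole-promoted silylation of the secondary alcohol, so that no alkoxide disturbs the sparteine-bound organolithium of step 7; the silyl ether is removed together with the MOM groups in step 8.

**Fragment B (benzylic bromide)**

Step 4
Reactants: 8 3,5-dihydroxybenzyl alcohol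
Product: 9 [3,5-bis(methoxymethoxy)phenyl]methanol
Conditions: MOMCl (2.1 equiv), K2CO3, acetone, 0 → 23 °C
Reagents that add atoms: chloromethyl methyl ether, COCCl
Why: Williamson-type O-alkylation in which only the two phenols, far more acidic than the benzylic alcohol, are ionised by K2CO3, so the benzylic hydroxyl should stay free.

Step 5
Reactants: 9 [3,5-bis(methoxymethoxy)phenyl]methanol
Product: 10 [2-bromo-3,5-bis(methoxymethoxy)phenyl]methanol
Conditions: NBS (1.0 equiv), MeCN, 0 °C, dark
Reagents that add atoms: N-bromosuccinimide, O=C1CCC(=O)N1Br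
Why: Electrophilic aromatic bromination at ring position 2 (the future C8a), para to one MOM ether and ortho to the other and less hindered than the position between the two ethers; one equivalent of NBS at 0 °C should stop at the monobromide.

Step 6
Reactants: 10 [2-bromo-3,5-bis(methoxymethoxy)phenyl]methanol
Product: 11 2-bromo-1-(bromomethyl)-3,5-bis(methoxymethoxy)benzene
Conditions: CBr4, PPh3, CH2Cl2, 0 °C
Reagents that add atoms: carbon tetrabromide, BrC(Br)(Br)Br
Why: Appel reaction, which converts the benzylic alcohol into the bromide under neutral conditions that the MOM acetals tolerate.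

**Union and completion**

Step 7
Reactants: 7 (10S)-10-[(tert-butyldimethylsilyl)oxy]dodecyl N,N-diisopropylcarbamate; 11 2-bromo-1-(bromomethyl)-3,5-bis(methoxymethoxy)benzene
Product: 16 2-[(2R,11S)-11-[(tert-butyldimethylsilyl)oxy]-2-hydroxytridecyl]-4,6-bis(methoxymethoxy)-N,N-diisopropylbenzamide, via lithiated carbamate 12 (not isolated), via bromo carbamate 13 (not isolated), via aryllithium 14 (not isolated), via cyclic lithium alkoxide 15 (not isolated)
Conditions: 7 (1.3 equiv), s-BuLi (1.25 equiv), (−)-sparteine (1.3 equiv), Et2O, −78 °C, 5 h; 11 (1.0 equiv), −78 °C, 3 h; t-BuLi (2.2 equiv), −78 → 23 °C; aq. NH4Cl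
Reagents that add atoms: none
Why: s-BuLi/(−)-sparteine removes the pro-S proton next to oxygen in 7 (Hoppe asymmetric deprotonation) to give the configurationally stable, dipole-stabilised organolithium 12, which should attack the benzylic bromide of 11 with retention (SE2) and so forge C3–C4 with C3 fixed as R in 13. t-BuLi then exchanges the bromine on C8a, and aryllithium 14 adds to the carbamate carbonyl (Parham-type cyclisation) to forge C1–C8a in the cyclic adduct 15. This closure of the six-membered ring O2–C1–C8a–C4a–C4–C3 is 6-exo-trig; on warming 15 should expel the C3 alkoxide in preference to LiN(iPr)2, so the ring reopens to the lithium alkoxide of 16 (net 1,5-O→C carbamoyl shift) and is closed for good in step 8. The closest known reaction types are the alkylation of sparteine-complexed lithiated O-alkyl carbamates and the anionic homo-Fries rearrangement of ortho-lithiated benzyl carbamates, here run in sequence in one flask. C3 is the only new stereocentre and is controlled by the chiral diamine in the deprotonation, independent of the distant silyloxy stereocentre. The step needs C-alkylation to outrun bromine–lithium exchange, which the much more electrophilic benzylic bromide and the absence of free s-BuLi (7 in excess) should secure, and it needs lithiation at C8a and not at C7 between the two MOM ethers, which the bromine placed on C8a secures.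

Step 8
Reactants: 16 2-[(2R,11S)-11-[(tert-butyldimethylsilyl)oxy]-2-hydroxytridecyl]-4,6-bis(methoxymethoxy)-N,N-diisopropylbenzamide
Product: 18 (3R)-6,8-dihydroxy-3-[(9S)-9-hydroxyundecyl]-3,4-dihydro-1H-isochromen-1-one (CNP0340379.1), via triol amide 17 (not isolated)
Conditions: HCl (3 M in MeOH), 50 °C; then evaporation, TsOH·H2O (1.5 equiv), toluene, 90 °C
Reagents that add atoms: none
Why: Acidic methanolysis cleaves the two MOM acetals and the silyl ether, and acid-catalysed acyl transfer from nitrogen to the C3 oxygen (lactonisation of a 2-(2-hydroxyalkyl)benzamide, 6-exo-trig) should then close the lactone ring with loss of diisopropylamine; no bond to either stereocentre is broken, so both configurations are retained.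

**Compound list**

1 | 8-bromooctan-1-ol | OCCCCCCCCBr | starting material
2 | N,N-diisopropylcarbamoyl chloride | CC(C)N(C(C)C)C(=O)Cl | starting material
3 | 8-bromooctyl N,N-diisopropylcarbamate | BrCCCCCCCCOC(=O)N(C(C)C)C(C)C | intermediate
4 | (S)-2-ethyloxirane [(S)-1,2-epoxybutane] | CC[C@H]1CO1 | starting material
5 | {8-[(diisopropylcarbamoyl)oxy]octyl}magnesium bromide | Br[Mg]CCCCCCCCOC(=O)N(C(C)C)C(C)C | intermediate
6 | (10S)-10-hydroxydodecyl N,N-diisopropylcarbamate | CC[C@H](O)CCCCCCCCCOC(=O)N(C(C)C)C(C)C | intermediate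
7 | (10S)-10-[(tert-butyldimethylsilyl)oxy]dodecyl N,N-diisopropylcarbamate | CC[C@H](O[Si](C)(C)C(C)(C)C)CCCCCCCCCOC(=O)N(C(C)C)C(C)C | intermediate
8 | 3,5-dihydroxybenzyl alcohol | OCc1cc(O)cc(O)c1 | starting material
9 | [3,5-bis(methoxymethoxy)phenyl]methanol | OCc1cc(OCOC)cc(OCOC)c1 | intermediate
10 | [2-bromo-3,5-bis(methoxymethoxy)phenyl]methanol | OCc1cc(OCOC)cc(OCOC)c1Br | intermediate
11 | 2-bromo-1-(bromomethyl)-3,5-bis(methoxymethoxy)benzene | BrCc1cc(OCOC)cc(OCOC)c1Br | intermediate
12 | (1S,10S)-10-[(tert-butyldimethylsilyl)oxy]-1-lithiododecyl N,N-diisopropylcarbamate (sparteine-bound) | CC[C@H](O[Si](C)(C)C(C)(C)C)CCCCCCCC[C@H]([Li])OC(=O)N(C(C)C)C(C)C | intermediate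
13 | (2R,11S)-1-[2-bromo-3,5-bis(methoxymethoxy)phenyl]-11-[(tert-butyldimethylsilyl)oxy]tridecan-2-yl N,N-diisopropylcarbamate | CC[C@H](O[Si](C)(C)C(C)(C)C)CCCCCCCC[C@H](Cc1cc(OCOC)cc(OCOC)c1Br)OC(=O)N(C(C)C)C(C)C | intermediate
14 | (2R,11S)-11-[(tert-butyldimethylsilyl)oxy]-1-[2-lithio-3,5-bis(methoxymethoxy)phenyl]tridecan-2-yl N,N-diisopropylcarbamate | CC[C@H](O[Si](C)(C)C(C)(C)C)CCCCCCCC[C@H](Cc1cc(OCOC)cc(OCOC)c1[Li])OC(=O)N(C(C)C)C(C)C | intermediate
15 | lithium (3R)-3-{(9S)-9-[(tert-butyldimethylsilyl)oxy]undecyl}-1-(diisopropylamino)-6,8-bis(methoxymethoxy)isochroman-1-olate (C1 undefined) | CC[C@H](O[Si](C)(C)C(C)(C)C)CCCCCCCC[C@@H]1Cc2cc(OCOC)cc(OCOC)c2C(O[Li])(N(C(C)C)C(C)C)O1 | intermediate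
16 | 2-[(2R,11S)-11-[(tert-butyldimethylsilyl)oxy]-2-hydroxytridecyl]-4,6-bis(methoxymethoxy)-N,N-diisopropylbenzamide | CC[C@H](O[Si](C)(C)C(C)(C)C)CCCCCCCC[C@@H](O)Cc1cc(OCOC)cc(OCOC)c1C(=O)N(C(C)C)C(C)C | intermediate
17 | 2-[(2R,11S)-2,11-dihydroxytridecyl]-4,6-dihydroxy-N,N-diisopropylbenzamide | CC[C@H](O)CCCCCCCC[C@@H](O)Cc1cc(O)cc(O)c1C(=O)N(C(C)C)C(C)C | intermediate
18 | (3R)-6,8-dihydroxy-3-[(9S)-9-hydroxyundecyl]-3,4-dihydro-1H-isochromen-1-one (CNP0340379.1) | CC[C@H](O)CCCCCCCC[C@@H]1Cc2cc(O)cc(O)c2C(=O)O1 | target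

**Step count.** Total: 8 steps. Longest linear sequence: 5 steps (1 → 2 → 3 → 7 → 8, or 4 → 5 → 6 → 7 → 8).

**Steps most likely to fail**

Step 7. Electron transfer from the lithiated carbamate to the benzylic bromide could erode the configuration at C3 and give Wurtz-type dimers. Deprotonation of the bromomethyl group or bromine–lithium exchange at C8a could also compete before the C-alkylation is complete. The fallback sets out from 7 and 11 and comes back to the route at 13; it makes the C3–C4 bond by a 1,2-metalate rearrangement instead of a direct alkylation. Bromide 11 is borylated (B2pin2, CuI, PPh3, LiOMe, DMF, 23 °C) to 2-{[2-bromo-3,5-bis(methoxymethoxy)phenyl]methyl}-4,4,5,5-tetramethyl-1,3,2-dioxaborolane F1. Organolithium 12, generated from 7 as in step 7, is trapped with F1 at −78 °C, and the boronate is warmed with MgBr2·OEt2 so that the benzyl group migrates from boron to C3 with inversion and expels the carbamate. This should give 2-{(2R,11S)-1-[2-bromo-3,5-bis(methoxymethoxy)phenyl]-11-[(tert-butyldimethylsilyl)oxy]tridecan-2-yl}-4,4,5,5-tetramethyl-1,3,2-dioxaborolane F2. NaOH/H2O2 oxidises it with retention to (2R,11S)-1-[2-bromo-3,5-bis(methoxymethoxy)phenyl]-11-[(tert-butyldimethylsilyl)oxy]tridecan-2-ol F3. Borylation with retention, migration with inversion and oxidation with retention together give the same configuration at C3 as the direct alkylation. F3 is carbamoylated with 2 (NaH, THF, 60 °C) to 13, now isolated, which is taken through the t-BuLi stage of step 7 to 16.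

Step 8. The twisted, doubly ortho-substituted diisopropylamide may resist acid-catalysed acyl transfer. Forcing conditions could then cause dehydration at the side-chain carbinol or substitution of the free resorcinol ring by formaldehyde equivalents from the MOM groups. The fallback sets out from 16 and comes back to the route at 18; it lowers the oxidation level of the amide before the ring is closed. Cp2Zr(H)Cl (3 equiv, THF, 23 °C) reduces the tertiary amide of 16 to the aldehyde, which closes onto the C3 hydroxyl to give (3R)-3-{(9S)-9-[(tert-butyldimethylsilyl)oxy]undecyl}-6,8-bis(methoxymethoxy)-3,4-dihydro-1H-isochromen-1-ol F4. TEMPO (cat.) with PhI(OAc)2 in CH2Cl2 oxidises the lactol to (3R)-3-{(9S)-9-[(tert-butyldimethylsilyl)oxy]undecyl}-6,8-bis(methoxymethoxy)-3,4-dihydro-1H-isochromen-1-one F5. HCl (3 M in MeOH) at 40 °C then removes the MOM and silyl groups to give 18.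

Step 2. Magnesium insertion may be sluggish and accompanied by Wurtz coupling, the organomagnesium may attack the carbamate of a second molecule, or MgBr2 may open 4 to a halohydrin. The fallback sets out from 1 and 4 and comes back to the route at 6; it introduces the carbamate only after the C–C bond is made. Alcohol 1 is protected (3,4-dihydro-2H-pyran, PPTS, CH2Cl2) as 2-[(8-bromooctyl)oxy]oxane F6. Its Grignard reagent opens 4 under CuI catalysis (aq. NH4Cl work-up) to (3S)-12-(oxan-2-yloxy)dodecan-3-ol F7. PPTS in MeOH removes the acetal to give (10S)-dodecane-1,10-diol F8. The hindered chloride 2 with Et3N in CH2Cl2 at 40 °C should then carbamoylate the primary hydroxyl selectively to give 6.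

**Further compounds**

F1 | step 7 | 2-{[2-bromo-3,5-bis(methoxymethoxy)phenyl]methyl}-4,4,5,5-tetramethyl-1,3,2-dioxaborolane | CC1(C)OB(Cc2cc(OCOC)cc(OCOC)c2Br)OC1(C)C
F2 | step 7 | 2-{(2R,11S)-1-[2-bromo-3,5-bis(methoxymethoxy)phenyl]-11-[(tert-butyldimethylsilyl)oxy]tridecan-2-yl}-4,4,5,5-tetramethyl-1,3,2-dioxaborolane | CC[C@H](O[Si](C)(C)C(C)(C)C)CCCCCCCC[C@@H](B1OC(C)(C)C(C)(C)O1)Cc1cc(OCOC)cc(OCOC)c1Br
F3 | step 7 | (2R,11S)-1-[2-bromo-3,5-bis(methoxymethoxy)phenyl]-11-[(tert-butyldimethylsilyl)oxy]tridecan-2-ol | CC[C@H](O[Si](C)(C)C(C)(C)C)CCCCCCCC[C@@H](O)Cc1cc(OCOC)cc(OCOC)c1Br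
F4 | step 8 | (3R)-3-{(9S)-9-[(tert-butyldimethylsilyl)oxy]undecyl}-6,8-bis(methoxymethoxy)-3,4-dihydro-1H-isochromen-1-ol | CC[C@H](O[Si](C)(C)C(C)(C)C)CCCCCCCC[C@@H]1Cc2cc(OCOC)cc(OCOC)c2C(O)O1
F5 | step 8 | (3R)-3-{(9S)-9-[(tert-butyldimethylsilyl)oxy]undecyl}-6,8-bis(methoxymethoxy)-3,4-dihydro-1H-isochromen-1-one | CC[C@H](O[Si](C)(C)C(C)(C)C)CCCCCCCC[C@@H]1Cc2cc(OCOC)cc(OCOC)c2C(=O)O1
F6 | step 2 | 2-[(8-bromooctyl)oxy]oxane | BrCCCCCCCCOC1CCCCO1
F7 | step 2 | (3S)-12-(oxan-2-yloxy)dodecan-3-ol | CC[C@H](O)CCCCCCCCCOC1CCCCO1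
F8 | step 2 | (10S)-dodecane-1,10-diol | CC[C@H](O)CCCCCCCCCO
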